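**Strategy.** Ring A is read as a syringoyl unit: syringic acid already carries C6-OMe, C7-O, C8-OMe and the C4a–C4 bond, and the two missing oxygens, O1 at C8a and the hydroxyl at C5, belong on its two equivalent ortho carbons. Both are brominated. The pyranone is then closed at O1–C8a, not at the usual O1–C2, by copper-catalysed intramolecular O-arylation of a 2-methoxy-1,3-diketone enolate onto either ortho C–Br; in the same pot the twin C5–Br and the B-ring C4'–Br are exchanged for hydroxyl. The precursor is a tribromo diketone assembled from two cheap symmetric arenes; phenolic oxygens enter as bromine, so only one protecting group is needed.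

Key step: step 5

Remark: the target has no stereocentre and no configurationally stable axis, so the single constitution drawn is the whole stereochemical task. The only stereocentre on the route (C2 of diketone 11) is formed racemic and is destroyed in step 5.

**Step 1**
Reactants: 1 syringic acid (4-hydroxy-3,5-dimethoxybenzoic acid)
Product: 3 4-(benzyloxy)-3,5-dimethoxybenzoic acid, via benzyl ester 2 (not isolated)
Conditions: BnBr (2.3 equiv), K2CO3 (2.5 equiv), DMF, 60 °C; then 2 M aq NaOH, MeOH, 60 °C; then 1 M HCl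
Reagents that add atoms: benzyl bromide, BrCc1ccccc1; sodium hydroxide, [Na+].[OH-]
Why: Williamson O-benzylation of the phenoxide and carboxylate followed by saponification of the unhindered benzyl ester should leave the aryl benzyl ether, which is inert to hydroxide.

**Step 2**
Reactants: 3 4-(benzyloxy)-3,5-dimethoxybenzoic acid
Product: 4 4-(benzyloxy)-2,6-dibromo-3,5-dimethoxybenzoic acid
Conditions: NBS (2.3 equiv), DMF, 0 °C → 45 °C, dark
Reagents that add atoms: N-bromosuccinimide, O=C1CCC(=O)N1Br
Why: electrophilic aromatic bromination should take both remaining ring C–H positions, each ortho to one methoxy and para to the other, while polar conditions in the dark spare the benzylic CH2.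

**Step 3**
Reactants: 5 1,4-dibromo-2,5-dimethoxybenzene; 6 N,2-dimethoxy-N-methylacetamide
Product: 8 1-(4-bromo-2,5-dimethoxyphenyl)-2-methoxyethan-1-one, via aryllithium 7 (not isolated)
Conditions: n-BuLi (1.0 equiv), THF, −78 °C; then 6, −78 → 0 °C; aq NH4Cl
Reagents that add atoms: none
Why: mono bromine–lithium exchange on the symmetric dibromide gives an ortho-methoxy-stabilised aryllithium, and Weinreb ketone synthesis stops at the ketone through the chelated tetrahedral intermediate.

**Step 4**
Reactants: 4 4-(benzyloxy)-2,6-dibromo-3,5-dimethoxybenzoic acid; 8 1-(4-bromo-2,5-dimethoxyphenyl)-2-methoxyethan-1-one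
Product: 11 1-[4-(benzyloxy)-2,6-dibromo-3,5-dimethoxyphenyl]-3-(4-bromo-2,5-dimethoxyphenyl)-2-methoxypropane-1,3-dione (racemic), via acid chloride 9 (not isolated), via lithium enolate 10 (not isolated)
Conditions: 4, (COCl)2, cat. DMF, CH2Cl2, 0 °C → rt, evaporate; 8, LiHMDS (2.1 equiv), THF, −78 °C; then crude 9 in THF, −78 → 0 °C; aq NH4Cl
Reagents that add atoms: none
Why: crossed Claisen-type C-acylation of the chelated ketone lithium enolate by the acid chloride should give the diketone, which the second equivalent of base stores as its diketonate; the new C2 stereocentre is racemic and is lost in step 5.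

**Step 5**
Reactants: 11 1-[4-(benzyloxy)-2,6-dibromo-3,5-dimethoxyphenyl]-3-(4-bromo-2,5-dimethoxyphenyl)-2-methoxypropane-1,3-dione
Product: 13 7-(benzyloxy)-5-hydroxy-2-(4-hydroxy-2,5-dimethoxyphenyl)-3,6,8-trimethoxy-4H-chromen-4-one, via 5-bromoflavone 12 (not isolated)
Conditions: Cu(acac)2 (10 mol%), N,N'-bis(4-hydroxy-2,6-dimethylphenyl)oxalamide (BHMPO, 10 mol%), Cs2CO3 (1.5 equiv), degassed DMSO (0.05 M), 80 °C; then LiOH·H2O (5 equiv), H2O (DMSO/H2O 4:1), 80–100 °C; 1 M HCl
Reagents that add atoms: lithium hydroxide, [Li+].[OH-]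
Why: Carbonate turns 11 into its diketonate, which binds copper through both oxygens and delivers it to an ortho C–Br of the twisted syringoyl ring; oxidative addition and C–O reductive elimination then forge O1–C8a to give 12, after which the same catalyst with hydroxide exchanges the C5–Br (assisted by chelation to the peri C4 carbonyl) and the C4'–Br for OH. The closest known reaction types are the Ullmann-type intramolecular O-arylation of 1-(2-bromoaryl)-1,3-diketones to flavones and the copper/oxalamide-catalysed hydroxylation of aryl bromides. The pyranone closes in a 6-exo ipso-substitution at an sp2 carbon by the enolate oxygen of the B-ring carbonyl, since C-arylation or attack by the proximal oxygen would need a four-membered ring. No stereocentre is formed, and the racemic C2 centre of 11 disappears when C2=C3 is established. The step needs site selectivity among three C–Br bonds: the two ortho bromines are exchanged by rotation about the C4–C4a bond, so either closure gives the same 12 with the survivor exactly at C5, while C4'–Br is out of reach of the tethered enolate and waits for hydroxide. Hydroxide is added only after ring closure so that the diketone is not exposed to retro-Claisen cleavage, and excess hydroxide in wet DMSO should keep the product phenoxides from competing as nucleophiles.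

**Step 6**
Reactants: 13 7-(benzyloxy)-5-hydroxy-2-(4-hydroxy-2,5-dimethoxyphenyl)-3,6,8-trimethoxy-4H-chromen-4-one
Product: 14 5,7-dihydroxy-2-(4-hydroxy-2,5-dimethoxyphenyl)-3,6,8-trimethoxy-4H-chromen-4-one (5,7,4'-trihydroxy-3,6,8,2',5'-pentamethoxyflavone)
Conditions: H2 (1 atm), 10% Pd/C, EtOAc/MeOH, rt
Reagents that add atoms: none
Why: hydrogenolysis of the single benzyl aryl ether should free the 7-OH, while the tetrasubstituted C2=C3 bond and the methyl ethers are untouched and no C–Br remains to be reduced.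

**Compound list**

1 | syringic acid (4-hydroxy-3,5-dimethoxybenzoic acid) | COc1cc(C(=O)O)cc(OC)c1O | starting material
2 | benzyl 4-(benzyloxy)-3,5-dimethoxybenzoate | COc1cc(C(=O)OCc2ccccc2)cc(OC)c1OCc1ccccc1 | intermediate (not isolated)
3 | 4-(benzyloxy)-3,5-dimethoxybenzoic acid | COc1cc(C(=O)O)cc(OC)c1OCc1ccccc1 | intermediate
4 | 4-(benzyloxy)-2,6-dibromo-3,5-dimethoxybenzoic acid | COc1c(Br)c(C(=O)O)c(Br)c(OC)c1OCc1ccccc1 | intermediate
5 | 1,4-dibromo-2,5-dimethoxybenzene | COc1cc(Br)c(OC)cc1Br | starting material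
6 | N,2-dimethoxy-N-methylacetamide | COCC(=O)N(C)OC | starting material
7 | (4-bromo-2,5-dimethoxyphenyl)lithium | [Li]c1cc(OC)c(Br)cc1OC | intermediate (not isolated)
8 | 1-(4-bromo-2,5-dimethoxyphenyl)-2-methoxyethan-1-one | COCC(=O)c1cc(OC)c(Br)cc1OC | intermediate
9 | 4-(benzyloxy)-2,6-dibromo-3,5-dimethoxybenzoyl chloride | COc1c(Br)c(C(Cl)=O)c(Br)c(OC)c1OCc1ccccc1 | intermediate (not isolated)
10 | lithium (Z)-1-(4-bromo-2,5-dimethoxyphenyl)-2-methoxyethen-1-olate (enolate of 8) | CO/C=C(\O[Li])c1cc(OC)c(Br)cc1OC | intermediate (not isolated)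
11 | 1-[4-(benzyloxy)-2,6-dibromo-3,5-dimethoxyphenyl]-3-(4-bromo-2,5-dimethoxyphenyl)-2-methoxypropane-1,3-dione (racemic) | COc1c(Br)c(C(=O)C(OC)C(=O)c2cc(OC)c(Br)cc2OC)c(Br)c(OC)c1OCc1ccccc1 | intermediate
12 | 7-(benzyloxy)-5-bromo-2-(4-bromo-2,5-dimethoxyphenyl)-3,6,8-trimethoxy-4H-chromen-4-one | COc1cc(-c2oc3c(OC)c(OCc4ccccc4)c(OC)c(Br)c3c(=O)c2OC)c(OC)cc1Br | intermediate (not isolated)
13 | 7-(benzyloxy)-5-hydroxy-2-(4-hydroxy-2,5-dimethoxyphenyl)-3,6,8-trimethoxy-4H-chromen-4-one | COc1cc(-c2oc3c(OC)c(OCc4ccccc4)c(OC)c(O)c3c(=O)c2OC)c(OC)cc1O | intermediate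
14 | 5,7-dihydroxy-2-(4-hydroxy-2,5-dimethoxyphenyl)-3,6,8-trimethoxy-4H-chromen-4-one | COc1cc(-c2oc3c(OC)c(O)c(OC)c(O)c3c(=O)c2OC)c(OC)cc1O | target

**Totals.** Total step count: 6. Longest linear sequence: 5 steps (steps 1, 2, 4, 5, 6); step 3 is the one-step branch to the B-ring ketone.

**Steps most likely to fail**

Step 5. Before ring closure, the crowded diketonate may fragment by retro-Claisen cleavage, or oxidative addition at the doubly ortho-substituted C–Br may be sluggish. Afterwards, hydroxide may open the pyranone, or the bromide-to-hydroxide exchange at C4' may stay incomplete. The fallback makes both ring-A C–O bonds on the acid under carboxylate assistance and closes the pyranone conventionally at O1–C2. It sets out from 4 (with enolate 10 from 8) and returns at 13. Acid 4 is heated with CuI (10 mol%) and aqueous NaOH at 100 °C (carboxylate-directed Ullmann hydroxylation) and acidified cold to give 4-(benzyloxy)-2,6-dihydroxy-3,5-dimethoxybenzoic acid F1. Acetone/TFAA/TFA should convert this into the salicylate acetonide 7-(benzyloxy)-5-hydroxy-6,8-dimethoxy-2,2-dimethyl-4H-1,3-benzodioxin-4-one F2. NaH/MOMCl in DMF then gives 7-(benzyloxy)-6,8-dimethoxy-5-(methoxymethoxy)-2,2-dimethyl-4H-1,3-benzodioxin-4-one F3. Lithium enolate 10 (2.2 equiv, THF, −78 → 0 °C) opens the dioxinone with loss of acetone to 1-[4-(benzyloxy)-2-hydroxy-3,5-dimethoxy-6-(methoxymethoxy)phenyl]-3-(4-bromo-2,5-dimethoxyphenyl)-2-methoxypropane-1,3-dione F4. HCl in MeOH at 50 °C should effect cyclodehydration and MOM removal to 7-(benzyloxy)-2-(4-bromo-2,5-dimethoxyphenyl)-5-hydroxy-3,6,8-trimethoxy-4H-chromen-4-one F5. Its single C4'–Br is hydroxylated with Cu(acac)2/BHMPO/LiOH in DMSO/H2O to give 13.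

Step 4. The hindered acid chloride 9 may acylate enolate 10 on oxygen (enol ester) or react incompletely. The fallback forms the C3–C4 bond by aldol addition and then adjusts the oxidation level. It sets out from 4 and 8 and returns at 11. Acid 4 is reduced with BH3·SMe2 in THF to [4-(benzyloxy)-2,6-dibromo-3,5-dimethoxyphenyl]methanol F6, which MnO2 in CH2Cl2 oxidises to 4-(benzyloxy)-2,6-dibromo-3,5-dimethoxybenzaldehyde F7. Addition of enolate 10 (from 8, LiHMDS, THF, −78 °C) should give 3-[4-(benzyloxy)-2,6-dibromo-3,5-dimethoxyphenyl]-1-(4-bromo-2,5-dimethoxyphenyl)-3-hydroxy-2-methoxypropan-1-one F8 as a diastereomer mixture of no consequence. Dess–Martin oxidation then gives 11.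

Step 2. Ipso attack at C1 may cause bromodecarboxylation, or the reaction may stall after the first bromine. The fallback masks the carboxyl as a methyl ester, so ipso loss of CO2 is impossible, and releases it by SN2 dealkylation, because the doubly ortho-substituted ester resists saponification. It sets out from 3 and returns at 4. MeI/K2CO3 in DMF gives methyl 4-(benzyloxy)-3,5-dimethoxybenzoate F9. NBS (2.3 equiv) in MeCN with catalytic TFA should give methyl 4-(benzyloxy)-2,6-dibromo-3,5-dimethoxybenzoate F10. LiI in refluxing pyridine followed by acidification then gives 4.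

**Further compounds**

F1 | step 5 | 4-(benzyloxy)-2,6-dihydroxy-3,5-dimethoxybenzoic acid | COc1c(O)c(C(=O)O)c(O)c(OC)c1OCc1ccccc1
F2 | step 5 | 7-(benzyloxy)-5-hydroxy-6,8-dimethoxy-2,2-dimethyl-4H-1,3-benzodioxin-4-one | COc1c(O)c2C(=O)OC(C)(C)Oc2c(OC)c1OCc1ccccc1
F3 | step 5 | 7-(benzyloxy)-6,8-dimethoxy-5-(methoxymethoxy)-2,2-dimethyl-4H-1,3-benzodioxin-4-one | COCOc1c(OC)c(OCc2ccccc2)c(OC)c2OC(C)(C)OC(=O)c12
F4 | step 5 | 1-[4-(benzyloxy)-2-hydroxy-3,5-dimethoxy-6-(methoxymethoxy)phenyl]-3-(4-bromo-2,5-dimethoxyphenyl)-2-methoxypropane-1,3-dione (racemic) | COCOc1c(OC)c(OCc2ccccc2)c(OC)c(O)c1C(=O)C(OC)C(=O)c1cc(OC)c(Br)cc1OC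
F5 | step 5 | 7-(benzyloxy)-2-(4-bromo-2,5-dimethoxyphenyl)-5-hydroxy-3,6,8-trimethoxy-4H-chromen-4-one | COc1cc(-c2oc3c(OC)c(OCc4ccccc4)c(OC)c(O)c3c(=O)c2OC)c(OC)cc1Br
F6 | step 4 | [4-(benzyloxy)-2,6-dibromo-3,5-dimethoxyphenyl]methanol | COc1c(Br)c(CO)c(Br)c(OC)c1OCc1ccccc1
F7 | step 4 | 4-(benzyloxy)-2,6-dibromo-3,5-dimethoxybenzaldehyde | COc1c(Br)c(C=O)c(Br)c(OC)c1OCc1ccccc1
F8 | step 4 | 3-[4-(benzyloxy)-2,6-dibromo-3,5-dimethoxyphenyl]-1-(4-bromo-2,5-dimethoxyphenyl)-3-hydroxy-2-methoxypropan-1-one (mixture of diastereomers) | COc1c(Br)c(C(O)C(OC)C(=O)c2cc(OC)c(Br)cc2OC)c(Br)c(OC)c1OCc1ccccc1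
F9 | step 2 | methyl 4-(benzyloxy)-3,5-dimethoxybenzoate | COC(=O)c1cc(OC)c(OCc2ccccc2)c(OC)c1
F10 | step 2 | methyl 4-(benzyloxy)-2,6-dibromo-3,5-dimethoxybenzoate | COC(=O)c1c(Br)c(OC)c(OCc2ccccc2)c(OC)c1Br
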